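**Retrosynthetic overview**
1. The last bond made is the CH2–CH2 bond between the allylic CH2 of the (E)-enyne and the first CH2 of the bromodienyl chain. It is formed by a copper-catalysed γ-selective (SN2') allyl–alkyl coupling of a B-alkyl-9-BBN, made in the flask from triene 20, with the 1-alkynylallyl phosphate 13, without protecting groups.
2. Enabling feature: the unit oxolane-C5–C≡C–CH=CH–CH2 is the 1,3-transposed form of a pent-1-en-4-yn-3-yl carbinol, so alkylation at its unsubstituted =CH2 terminus makes the bond and the conjugated (E)-alkene together; the partner carbon is the terminal CH2 of a monosubstituted alkene, which hydroboration turns into the nucleophile.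
3. Phosphate 13 comes from alkyne 9 and acrolein; 9 comes from aldehyde 8 (Ohira–Bestmann), whose ester arm is built by cross-metathesis and hydrogenation.
4. Ring order: the only ring, the 2,5-trans oxolane, is closed in step 2 by a Mukaiyama aerobic oxidative cyclisation (5-exo) of (S)-octa-1,7-dien-4-ol, made from epoxide 1.
5. Triene 20 comes from a Z-selective Wittig reaction of the but-3-enyl ylide with (E)-3-bromoacrolein 17.

Key step: step 12

Remark: the target is the 2,5-trans oxolane with CIP descriptors (2R,5S); epoxide 1 is taken as commercial, and 12 and 13 are carried as mixtures of epimers at the carbinol carbon, which is not a stereocentre of the target.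

Step 1
Reactants: 1 (S)-2-(but-3-en-1-yl)oxirane; 2 vinylmagnesium bromide
Product: 3 (S)-octa-1,7-dien-4-ol
Conditions: vinylMgBr (1.5 equiv), CuI (10 mol%), THF, −30 to 0 °C; aq. NH4Cl
Reagents that add atoms: none
Why: Copper-catalysed Grignard opening of a terminal epoxide (SN2 at the CH2 carbon); the stereocentre of 1 is not involved and is carried over unchanged as the (S)-carbinol.

Step 2
Reactants: 3 (S)-octa-1,7-dien-4-ol
Product: 4 [(2S,5S)-5-(prop-2-en-1-yl)oxolan-2-yl]methanol
Conditions: Co(modp)2 (15 mol%), O2 (1 atm), t-BuOOH (10 mol%), i-PrOH, 55 °C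
Reagents that add atoms: dioxygen, O=O
Why: Mukaiyama aerobic oxidative cyclisation: the cobalt-bound alkoxide closes 5-exo onto the bishomoallylic alkene and oxygen trapping gives the CH2OH group, the new ring stereocentre being set 2,5-trans by the carbinol centre (substituent pseudo-equatorial in the chair-like transition state); the allyl alkene would need a 4-exo closure and should be spared.

Step 3
Reactants: 4 [(2S,5S)-5-(prop-2-en-1-yl)oxolan-2-yl]methanol; 5 methyl acrylate
Product: 6 methyl (2E)-4-[(2S,5S)-5-(hydroxymethyl)oxolan-2-yl]but-2-enoate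
Conditions: methyl acrylate (5 equiv), Hoveyda–Grubbs 2nd-generation catalyst (3 mol%), CH2Cl2, 40 °C
Reagents that add atoms: none
Why: Olefin cross-metathesis of a terminal alkene with an acrylate, which does not homodimerise readily; the free alcohol is tolerated and the alkene geometry is irrelevant because it is hydrogenated next.

Step 4
Reactants: 6 methyl (2E)-4-[(2S,5S)-5-(hydroxymethyl)oxolan-2-yl]but-2-enoate
Product: 7 methyl 4-[(2R,5S)-5-(hydroxymethyl)oxolan-2-yl]butanoate
Conditions: H2 (1 atm), 10% Pd/C, EtOAc, rt
Reagents that add atoms: none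
Why: Heterogeneous hydrogenation of the only C=C bond; no stereocentre is touched (the descriptor at the chain-bearing ring carbon changes from S to R only through the CIP ranking).

Step 5
Reactants: 7 methyl 4-[(2R,5S)-5-(hydroxymethyl)oxolan-2-yl]butanoate
Product: 8 methyl 4-[(2R,5S)-5-formyloxolan-2-yl]butanoate
Conditions: TEMPO (10 mol%), PhI(OAc)2 (1.2 equiv), CH2Cl2, rt
Reagents that add atoms: none
Why: TEMPO/PhI(OAc)2 (oxoammonium) oxidation stops at the aldehyde and is mild enough to leave the α-alkoxy stereocentre intact.

Step 6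
Reactants: 8 methyl 4-[(2R,5S)-5-formyloxolan-2-yl]butanoate
Product: 9 methyl 4-[(2R,5S)-5-ethynyloxolan-2-yl]butanoate
Conditions: Ohira–Bestmann reagent (1.3 equiv), K2CO3 (2 equiv), MeOH, 0 °C to rt
Reagents that add atoms: dimethyl (1-diazo-2-oxopropyl)phosphonate, COP(=O)(OC)C(=[N+]=[N-])C(C)=O
Why: Seyferth–Gilbert homologation in the Ohira–Bestmann variant (diazophosphonate addition, then 1,2-H shift of the alkylidene carbene); the methyl ester is invariant to K2CO3/MeOH and the aldehyde should be consumed fast enough at 0 °C to keep the ring stereocentre.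

Step 7
Reactants: 9 methyl 4-[(2R,5S)-5-ethynyloxolan-2-yl]butanoate; 10 acrolein
Product: 12 methyl 4-[(2R,5S)-5-(3-hydroxypent-4-en-1-yn-1-yl)oxolan-2-yl]butanoate, via methylzinc acetylide 11 (not isolated)
Conditions: Me2Zn (2 equiv), ProPhenol ligand (10 mol%), Ph3P=O (20 mol%), toluene, 0 °C; then acrolein (2.5 equiv), 0–4 °C; aq. NH4Cl
Reagents that add atoms: none
Why: Ligand-accelerated 1,2-addition of a zinc acetylide to an enal; dimethylzinc deprotonates only the alkyne and does not attack the ester, and the new carbinol centre is irrelevant because it disappears in step 12.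

Step 8
Reactants: 12 methyl 4-[(2R,5S)-5-(3-hydroxypent-4-en-1-yn-1-yl)oxolan-2-yl]butanoate
Product: 13 methyl 4-[(2R,5S)-5-{3-[(diethoxyphosphoryl)oxy]pent-4-en-1-yn-1-yl}oxolan-2-yl]butanoate
Conditions: ClP(O)(OEt)2 (1.5 equiv), pyridine (3 equiv), DMAP (10 mol%), CH2Cl2, 0 °C; short Et3N-deactivated silica plug; used at once
Reagents that add atoms: diethyl chlorophosphate, CCOP(=O)(Cl)OCC
Why: O-Phosphorylation of a secondary alcohol under nucleophilic catalysis; nothing else in 12 is nucleophilic.

Step 9
Reactants: 14 3,3-diethoxyprop-1-yne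
Product: 16 (1E)-1-bromo-3,3-diethoxyprop-1-ene, via alkenylzirconocene 15 (not isolated)
Conditions: Cp2Zr(H)Cl (1.1 equiv), THF, rt; then NBS (1.1 equiv), 0 °C
Reagents that add atoms: N-bromosuccinimide, BrN1C(=O)CCC1=O
Why: Hydrozirconation is a syn addition that places zirconium on the terminal carbon, and bromodezirconation with NBS goes with retention, so the E-bromoalkene should result; the acetal is inert.

Step 10
Reactants: 16 (1E)-1-bromo-3,3-diethoxyprop-1-ene
Product: 17 (2E)-3-bromoprop-2-enal
Conditions: 10% aq. oxalic acid on SiO2, CH2Cl2, rt; dried solution used directly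
Reagents that add atoms: water, O
Why: Acid-catalysed acetal hydrolysis; the E-configured β-bromoenal is the thermodynamic isomer, so acid should not erode the geometry.

Step 11
Reactants: 18 (but-3-en-1-yl)triphenylphosphonium bromide; 17 (2E)-3-bromoprop-2-enal
Product: 20 (4Z,6E)-7-bromohepta-1,4,6-triene, via phosphorus ylide 19 (not isolated)
Conditions: NaHMDS (1.0 equiv), THF, 0 °C; then 17, −78 °C to rt
Reagents that add atoms: none
Why: Wittig olefination of a non-stabilised ylide under lithium-free conditions gives the Z-alkene through the kinetically favoured cis-oxaphosphetane; the E-bromoalkene of 17 is not touched.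

Step 12
Reactants: 20 (4Z,6E)-7-bromohepta-1,4,6-triene; 13 methyl 4-[(2R,5S)-5-{3-[(diethoxyphosphoryl)oxy]pent-4-en-1-yn-1-yl}oxolan-2-yl]butanoate
Product: 23 methyl 4-[(2R,5S)-5-[(3E,9Z,11E)-12-bromododeca-3,9,11-trien-1-yn-1-yl]oxolan-2-yl]butanoate, via B-alkyl-9-BBN 21 (not isolated), via potassium alkylborate 22 (not isolated)
Conditions: 20 (1.5 equiv), 9-BBN-H dimer (0.75 equiv), THF, 0 °C to rt; then KOtBu (1.4 equiv), CuOAc (10 mol%), 13 (1.0 equiv), THF, 50 °C
Reagents that add atoms: none
Why: 9-BBN adds anti-Markovnikov to the only monosubstituted alkene of 20 (the Z-disubstituted and the bromine-bearing diene alkenes react far more slowly), tert-butoxide converts 21 into borate 22, and 22 hands its primary alkyl group to copper(I). The alkylcopper(I) species then attacks the unsubstituted =CH2 terminus of 13 anti to the phosphate (SN2'-type oxidative addition to a γ-σ-allylcopper(III), then reductive elimination), which forms the CH2–CH2 bond and moves the double bond into conjugation with the alkyne. The closest known reaction type is the copper-catalysed γ-selective allyl–alkyl coupling of B-alkyl-9-BBN reagents with secondary allylic phosphates, which gives E-alkenes with 1,3-transposition. No ring is closed and no stereocentre is formed: the carbinol centre of 13 (either epimer) is erased, and the new alkene should be E because the reacting conformer keeps the carbinol hydrogen, not the alkynyl group, in the plane of the vinyl group (allylic 1,3-strain). The step needs γ-attack on the vinyl group rather than on the alkyne (which would give a vinylallene) or at the carbinol carbon; the substrate offers an unhindered terminal CH2 against an alkyne carbon that carries the branched, α-oxygenated oxolanyl group, and only the vinyl pathway gives a conjugated product. Ester, oxolane and the 1-bromodiene should be inert, since the butoxide is bound in the borate and copper(I) does not insert into alkenyl bromides at this temperature.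

**Compound list**
1 | (S)-2-(but-3-en-1-yl)oxirane | C=CCC[C@H]1CO1 | starting material
2 | vinylmagnesium bromide | C=C[Mg]Br | starting material
3 | (S)-octa-1,7-dien-4-ol | C=CC[C@@H](O)CCC=C | intermediate
4 | [(2S,5S)-5-(prop-2-en-1-yl)oxolan-2-yl]methanol | C=CC[C@@H]1CC[C@@H](CO)O1 | intermediate
5 | methyl acrylate | C=CC(=O)OC | starting material
6 | methyl (2E)-4-[(2S,5S)-5-(hydroxymethyl)oxolan-2-yl]but-2-enoate | COC(=O)/C=C/C[C@@H]1CC[C@@H](CO)O1 | intermediate
7 | methyl 4-[(2R,5S)-5-(hydroxymethyl)oxolan-2-yl]butanoate | COC(=O)CCC[C@@H]1CC[C@@H](CO)O1 | intermediate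
8 | methyl 4-[(2R,5S)-5-formyloxolan-2-yl]butanoate | COC(=O)CCC[C@@H]1CC[C@@H](C=O)O1 | intermediate
9 | methyl 4-[(2R,5S)-5-ethynyloxolan-2-yl]butanoate | COC(=O)CCC[C@@H]1CC[C@@H](C#C)O1 | intermediate
10 | acrolein (prop-2-enal) | C=CC=O | starting material
11 | methylzinc acetylide of 9 | COC(=O)CCC[C@@H]1CC[C@@H](C#C[Zn]C)O1 | intermediate
12 | methyl 4-[(2R,5S)-5-(3-hydroxypent-4-en-1-yn-1-yl)oxolan-2-yl]butanoate (both carbinol epimers) | COC(=O)CCC[C@@H]1CC[C@@H](C#CC(O)C=C)O1 | intermediate
13 | methyl 4-[(2R,5S)-5-{3-[(diethoxyphosphoryl)oxy]pent-4-en-1-yn-1-yl}oxolan-2-yl]butanoate (both carbinol epimers) | COC(=O)CCC[C@@H]1CC[C@@H](C#CC(OP(=O)(OCC)OCC)C=C)O1 | intermediate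
14 | 3,3-diethoxyprop-1-yne | C#CC(OCC)OCC | starting material
15 | chlorobis(cyclopentadienyl)[(1E)-3,3-diethoxyprop-1-en-1-yl]zirconium | CCOC(OCC)/C=C/[Zr](Cl)(C1C=CC=C1)C1C=CC=C1 | intermediate
16 | (1E)-1-bromo-3,3-diethoxyprop-1-ene | CCOC(OCC)/C=C/Br | intermediate
17 | (2E)-3-bromoprop-2-enal | O=C/C=C/Br | intermediate
18 | (but-3-en-1-yl)triphenylphosphonium bromide | C=CCC[P+](c1ccccc1)(c1ccccc1)c1ccccc1.[Br-] | starting material
19 | (but-3-en-1-ylidene)triphenylphosphorane | C=CCC=P(c1ccccc1)(c1ccccc1)c1ccccc1 | intermediate
20 | (4Z,6E)-7-bromohepta-1,4,6-triene | C=CC/C=C\C=C\Br | intermediate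
21 | 9-[(4Z,6E)-7-bromohepta-4,6-dien-1-yl]-9-borabicyclo[3.3.1]nonane | Br/C=C/C=C\CCCB1C2CCCC1CCC2 | intermediate
22 | potassium 9-[(4Z,6E)-7-bromohepta-4,6-dien-1-yl]-9-tert-butoxy-9-boranuidabicyclo[3.3.1]nonane | CC(C)(C)O[B-]1(CCC/C=C\C=C\Br)C2CCCC1CCC2.[K+] | intermediate
23 | methyl 4-[(2R,5S)-5-[(3E,9Z,11E)-12-bromododeca-3,9,11-trien-1-yn-1-yl]oxolan-2-yl]butanoate | COC(=O)CCC[C@@H]1CC[C@@H](C#C/C=C/CCCC/C=C\C=C\Br)O1 | target

Total step count: 12. Longest linear sequence: 9 steps (steps 1–8, then step 12).

**Steps most likely to fail**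

1. Step 12. Copper may add to the alkyne instead of the vinyl group (propargylic SN2' to a vinylallene). The E/Z ratio of the new alkene may be lower than hoped because the alkynyl group is slim. The doubly activated phosphate may also ionise or transpose before it couples. The fallback moves the fragment union to the alkyne–alkene bond, which needs no site selection; it sets out from alkyne 9 and aldehyde 17 and comes back to the route at 23. 7-Bromohept-1-yne and PPh3 (MeCN, reflux) would give (hept-6-yn-1-yl)triphenylphosphonium bromide F1. Its ylide (NaHMDS, 1 equiv, THF, −78 °C) and 17 would give (1E,3Z)-1-bromodeca-1,3-dien-9-yne F2 by the same Z-selective Wittig reaction as in step 11. Hydrozirconation of the terminal alkyne (Cp2Zr(H)Cl, THF, 0 °C) and iodination (I2) would give (1E,7Z,9E)-10-bromo-1-iododeca-1,7,9-triene F3. Sonogashira coupling of F3 with 9 (Pd(PPh3)4, CuI, Et2NH, THF, rt), in which the C–I bond reacts well before the C–Br bond, would give 23 with the E-geometry fixed by the vinyl iodide.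

2. Step 7. Zincation of the alkyne may be slow or incomplete, and acrolein may polymerise or undergo conjugate addition before 1,2-addition. The fallback sets out from 9 and comes back at 12. Iodination of the alkyne (NIS, AgNO3 cat., acetone, rt) would give methyl 4-[(2R,5S)-5-(iodoethynyl)oxolan-2-yl]butanoate F4. Chromium(II)-mediated addition of F4 to acrolein 10 (CrCl2, NiCl2 cat., THF, rt; Nozaki–Hiyama–Kishi-type alkynylation, aldehyde-selective and ester-tolerant) would give 12.

3. Step 11. The bromoenal may decompose or polymerise under the basic conditions, volatile material may be lost, and Z-selectivity may erode. The fallback sets out from phosphonium salt 18 and comes back at 20, making the bromodiene by hydrozirconation–bromination instead of from the bromoenal (steps 9 and 10 are then not needed for this half). Ylide 19 and commercial 3-(trimethylsilyl)prop-2-ynal (THF, −78 °C) would give trimethyl[(3Z)-hepta-3,6-dien-1-yn-1-yl]silane F5. K2CO3 in MeOH would give (4Z)-hepta-1,4-dien-6-yne F6, kept in solution because it is volatile. Cp2Zr(H)Cl (1.0 equiv, THF, 0 °C, alkyne-selective) followed by NBS would give 20.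

**Further compounds**
F1 | step 12 | (hept-6-yn-1-yl)triphenylphosphonium bromide | C#CCCCCC[P+](c1ccccc1)(c1ccccc1)c1ccccc1.[Br-]
F2 | step 12 | (1E,3Z)-1-bromodeca-1,3-dien-9-yne | C#CCCCC/C=C\C=C\Br
F3 | step 12 | (1E,7Z,9E)-10-bromo-1-iododeca-1,7,9-triene | I/C=C/CCCC/C=C\C=C\Br
F4 | step 7 | methyl 4-[(2R,5S)-5-(iodoethynyl)oxolan-2-yl]butanoate | COC(=O)CCC[C@@H]1CC[C@@H](C#CI)O1
F5 | step 11 | trimethyl[(3Z)-hepta-3,6-dien-1-yn-1-yl]silane | C=CC/C=C\C#C[Si](C)(C)C
F6 | step 11 | (4Z)-hepta-1,4-dien-6-yne | C=CC/C=C\C#C
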